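**Strategy.** Each of the three flavan units is traced to one racemic flavan-3-one. Its ring C, in every unit including the terminal lower one, is disconnected at the two bonds that join it to ring A: O1–C8a and C4–C4a, on adjacent aromatic carbons. Both form at once when 3,5-bis(benzyloxy)benzyne adds across the C=O group of an α-benzyloxycinnamaldehyde. The benzoxete opens to an o-quinone methide and a 6π oxa-electrocyclisation closes ring C, so the aldehyde oxygen, first bound to C4, ends as O1. Enol ether hydrolysis, dynamic kinetic reduction to both cis antipodes, C4 oxidation, two 4→8 Friedel–Crafts couplings and hydrogenolysis complete the trimer.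

Key step: step 4

Remark on the structure: the target is read as epiafzelechin-(4β→8)-ent-epiafzelechin-(4α→8)-epiafzelechin. The upper unit is (2R,3R,4R), the middle unit (2S,3S,4R) and the lower unit (2R,3R); every unit is 2,3-cis and both interflavan bonds are 3,4-trans.

Assumption on the chemistry: RuCl[(R,R)-TsDPEN](p-cymene) is taken to give the (3R) alcohol, with the α-aryloxy arm of the ketone in the position an aryl group takes in acetophenone reductions. If the sense proves opposite, the catalysts of step 6 and step 7 change places; both antipodes are consumed in the route either way.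

**Step 1**
Reactants: 1 4-(benzyloxy)benzaldehyde; 2 2-(benzyloxy)acetaldehyde
Product: 4 (Z)-2-(benzyloxy)-3-[4-(benzyloxy)phenyl]prop-2-enal, via aldol adduct 3 (not isolated)
Conditions: KOH (cat.), MeOH, 0 °C to rt; 2 added slowly to 1 (2 equiv)
Reagents that add atoms: none
Why: Claisen–Schmidt crossed aldol condensation, in which the non-enolisable aryl aldehyde accepts the enolate of the α-alkoxy aldehyde and E1cB loss of water should give the conjugated enal with the aryl group trans to the formyl group (Z).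

**Step 2**
Reactants: 5 3,5-bis(benzyloxy)phenol
Product: 6 3,5-bis(benzyloxy)-2-bromophenol
Conditions: NBS (1.0 equiv), i-Pr2NH (cat.), CH2Cl2, 0 °C
Reagents that add atoms: N-bromosuccinimide, O=C1CCC(=O)N1Br
Why: amine-catalysed ortho-selective electrophilic bromination of a phenol; the two ortho positions are equivalent and the para position is shielded by two benzyloxy groups, so the 2-bromide should dominate.

**Step 3**
Reactants: 6 3,5-bis(benzyloxy)-2-bromophenol
Product: 9 3,5-bis(benzyloxy)-2-(trimethylsilyl)phenyl trifluoromethanesulfonate, via aryl trimethylsilyl ether 7 (not isolated), via lithium 2-silylphenoxide 8 (not isolated)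
Conditions: HMDS, THF, 70 °C, concentrate; n-BuLi, THF, −78 °C; Tf2O, −78 °C to rt
Reagents that add atoms: hexamethyldisilazane, C[Si](C)(C)N[Si](C)(C)C; trifluoromethanesulfonic anhydride, O=S(=O)(OS(=O)(=O)C(F)(F)F)C(F)(F)F
Why: standard route to an o-silylaryl triflate (O-silylation, bromine–lithium exchange, retro-Brook 1,3-O-to-C silyl shift, O-triflation); exchange at −78 °C should outrun benzylic deprotonation of the benzyl ethers.

**Step 4**
Reactants: 9 3,5-bis(benzyloxy)-2-(trimethylsilyl)phenyl trifluoromethanesulfonate; 4 (Z)-2-(benzyloxy)-3-[4-(benzyloxy)phenyl]prop-2-enal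
Product: 13 rac-3,5,7-tris(benzyloxy)-2-[4-(benzyloxy)phenyl]-2H-chromene, via 3,5-bis(benzyloxy)benzyne 10 (not isolated), via benzoxete 11 (not isolated), via o-quinone methide 12 (not isolated)
Conditions: CsF (3 equiv), MeCN, rt to 40 °C; 9 added slowly to 4 (1.5 equiv)
Reagents that add atoms: none
Why: Fluoride removes the silyl group of 9 and triflate leaves to give aryne 10; the carbonyl oxygen of 4 adds to the aryne carbon remote from the adjacent benzyloxy group (O1–C8a) and the aryl anion closes on the carbonyl carbon (C4–C4a), a formal [2+2] cycloaddition to benzoxete 11. Thermal 4π ring opening breaks the old C4–O bond to give o-quinone methide 12, whose 1-oxatriene closes ring C by a disrotatory 6π oxa-electrocyclisation (O1–C2); the four-membered ring is only transient. The closest known reaction is the aryne/α,β-unsaturated aldehyde synthesis of 2H-chromenes, a relative of the aryne insertions into aldehyde and formamide C=O bonds. The only new stereocenter, C2, forms without control and is left racemic on purpose, because steps 6 and 7 reset it. The step needs regioselectivity on the unsymmetrical aryne, secured by the 3-benzyloxy group, which directs the nucleophilic oxygen to the distal carbon and so gives the 5,7-dioxygenated pattern. It also needs electrocyclisation to win over capture of 12 by a second aryne, secured by slow generation of 10 in excess 4.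

**Step 5**
Reactants: 13 rac-3,5,7-tris(benzyloxy)-2-[4-(benzyloxy)phenyl]-2H-chromene
Product: 14 rac-5,7-bis(benzyloxy)-2-[4-(benzyloxy)phenyl]chroman-3-one
Conditions: p-TsOH·H2O (cat.), acetone/H2O, rt, under argon
Reagents that add atoms: water, O
Why: acid-catalysed enol ether hydrolysis (protonation at C4, hydration of the C3 oxocarbenium ion, loss of benzyl alcohol) should turn C4 into the methylene group and C3 into the ketone, while the aryl benzyl ethers are stable to dilute acid.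

**Step 6**
Reactants: 14 rac-5,7-bis(benzyloxy)-2-[4-(benzyloxy)phenyl]chroman-3-one (about two thirds of the material)
Product: 15 (2R,3R)-5,7-bis(benzyloxy)-2-[4-(benzyloxy)phenyl]chroman-3-ol
Conditions: RuCl[(R,R)-TsDPEN](p-cymene) (2 mol %), HCO2H/Et3N (2:5), DMF, 40 °C
Reagents that add atoms: none
Why: Noyori–Ikariya asymmetric transfer hydrogenation with dynamic kinetic resolution; C2–H (α to the ketone, benzylic, α to oxygen) epimerises through the enol under the amine base, the catalyst fixes the face of hydride delivery at C3, and only the C2 epimer with its aryl group anti to the incoming hydride reacts fast, so the 2,3-cis alcohol should result.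

**Step 7**
Reactants: 14 rac-5,7-bis(benzyloxy)-2-[4-(benzyloxy)phenyl]chroman-3-one (the remaining third)
Product: 16 (2S,3S)-5,7-bis(benzyloxy)-2-[4-(benzyloxy)phenyl]chroman-3-ol
Conditions: RuCl[(S,S)-TsDPEN](p-cymene) (2 mol %), HCO2H/Et3N (2:5), DMF, 40 °C
Reagents that add atoms: none
Why: the same dynamic kinetic asymmetric transfer hydrogenation with the enantiomeric catalyst should give the mirror-image 2,3-cis alcohol, C3 set by the catalyst and C2 following by epimerisation.

**Step 8**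
Reactants: 16 (2S,3S)-5,7-bis(benzyloxy)-2-[4-(benzyloxy)phenyl]chroman-3-ol
Product: 18 (2S,3S,4R)-5,7-bis(benzyloxy)-2-[4-(benzyloxy)phenyl]-4-(2-hydroxyethoxy)chroman-3-ol, via (2S,3S)-flavan-4-ylium hydroquinonate 17 (not isolated)
Conditions: DDQ (2 equiv), ethylene glycol (excess), DMAP (cat.), CH2Cl2, rt
Reagents that add atoms: ethylene glycol, OCCO
Why: DDQ benzylic oxidation, in which hydride abstraction at C4 gives the cation, stabilised by the ortho and para oxygens of ring A, as its ion pair 17 with the reduced quinone, and the glycol should add anti to the 3-hydroxyl and 2-aryl groups (3,4-trans), a configuration that is lost again in step 9.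

**Step 9**
Reactants: 18 (2S,3S,4R)-5,7-bis(benzyloxy)-2-[4-(benzyloxy)phenyl]-4-(2-hydroxyethoxy)chroman-3-ol; 15 (2R,3R)-5,7-bis(benzyloxy)-2-[4-(benzyloxy)phenyl]chroman-3-ol
Product: 20 (2R,3R)-5,7-bis(benzyloxy)-2-[4-(benzyloxy)phenyl]-8-{(2S,3S,4S)-5,7-bis(benzyloxy)-2-[4-(benzyloxy)phenyl]-3-hydroxychroman-4-yl}chroman-3-ol, via (2S,3S)-flavan-4-ylium triflate 19 (not isolated)
Conditions: Me3SiOTf (0.2 equiv), CH2Cl2, −78 to −40 °C; 15 (4 equiv, excess recovered)
Reagents that add atoms: none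
Why: Lewis-acid-promoted Friedel–Crafts alkylation; Me3SiOTf ionises the C4–O bond of 18 to the cation triflate 19, which C8 of 15 (the more accessible and more nucleophilic ring A position) should attack on the face opposite the cis 2-aryl and 3-hydroxyl groups, setting the new C4 center 3,4-trans.

**Step 10**
Reactants: 15 (2R,3R)-5,7-bis(benzyloxy)-2-[4-(benzyloxy)phenyl]chroman-3-ol
Product: 22 (2R,3R,4S)-5,7-bis(benzyloxy)-2-[4-(benzyloxy)phenyl]-4-(2-hydroxyethoxy)chroman-3-ol, via (2R,3R)-flavan-4-ylium hydroquinonate 21 (not isolated)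
Conditions: DDQ (2 equiv), ethylene glycol (excess), DMAP (cat.), CH2Cl2, rt
Reagents that add atoms: ethylene glycol, OCCO
Why: the same DDQ benzylic oxidation at C4 as in step 8, hydride abstraction giving the ion pair 21 and the glycol adding trans to the 3-hydroxyl group.

**Step 11**
Reactants: 22 (2R,3R,4S)-5,7-bis(benzyloxy)-2-[4-(benzyloxy)phenyl]-4-(2-hydroxyethoxy)chroman-3-ol; 20 hexa-O-benzyl dimer
Product: 24 nona-O-benzyl epiafzelechin-(4β→8)-ent-epiafzelechin-(4α→8)-epiafzelechin, via (2R,3R)-flavan-4-ylium triflate 23 (not isolated)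
Conditions: Me3SiOTf (0.2 equiv), CH2Cl2, −78 °C; 20 (3 equiv, excess recovered)
Reagents that add atoms: none
Why: Friedel–Crafts alkylation of the only free C8 of 20 (on its upper unit) by the cation triflate 23 that Me3SiOTf releases from 22, attack anti to the 2-aryl and 3-hydroxyl groups giving the 3,4-trans (4R) center; low temperature should prevent acid cleavage of the first interflavan bond.

**Step 12**
Reactants: 24 nona-O-benzyl trimer
Product: 25 epiafzelechin-(4β→8)-ent-epiafzelechin-(4α→8)-epiafzelechin (CNP0191553.2)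
Conditions: H2 (1 atm), Pd(OH)2/C, THF/MeOH/H2O, rt
Reagents that add atoms: none
Why: catalytic hydrogenolysis of the nine benzyl ethers; the interflavan C–C bonds, the secondary alcohols and all stereocenters should be untouched.

**Compound list**

1 | 4-(benzyloxy)benzaldehyde | O=Cc1ccc(OCc2ccccc2)cc1 | starting material
2 | 2-(benzyloxy)acetaldehyde | O=CCOCc1ccccc1 | starting material
3 | 2-(benzyloxy)-3-[4-(benzyloxy)phenyl]-3-hydroxypropanal (aldol adduct, diastereomer mixture, not isolated) | O=CC(OCc1ccccc1)C(O)c1ccc(OCc2ccccc2)cc1 | intermediate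
4 | (Z)-2-(benzyloxy)-3-[4-(benzyloxy)phenyl]prop-2-enal | O=C/C(OCc1ccccc1)=C/c1ccc(OCc2ccccc2)cc1 | intermediate
5 | 3,5-bis(benzyloxy)phenol | Oc1cc(OCc2ccccc2)cc(OCc2ccccc2)c1 | starting material
6 | 3,5-bis(benzyloxy)-2-bromophenol | Oc1cc(OCc2ccccc2)cc(OCc2ccccc2)c1Br | intermediate
7 | [3,5-bis(benzyloxy)-2-bromophenoxy]trimethylsilane (not isolated) | C[Si](C)(C)Oc1cc(OCc2ccccc2)cc(OCc2ccccc2)c1Br | intermediate
8 | lithium 3,5-bis(benzyloxy)-2-(trimethylsilyl)phenoxide (not isolated) | [Li+].[O-]c1cc(OCc2ccccc2)cc(OCc2ccccc2)c1[Si](C)(C)C | intermediate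
9 | 3,5-bis(benzyloxy)-2-(trimethylsilyl)phenyl trifluoromethanesulfonate | C[Si](C)(C)c1c(OCc2ccccc2)cc(OCc2ccccc2)cc1OS(=O)(=O)C(F)(F)F | intermediate
10 | 3,5-bis(benzyloxy)benzyne (not isolated) | C1#CC(OCc2ccccc2)=CC(OCc2ccccc2)=C1 | intermediate
11 | rac-3,5-bis(benzyloxy)-2-{(Z)-1-(benzyloxy)-2-[4-(benzyloxy)phenyl]ethenyl}-2H-benzo[b]oxete (not isolated) | O1C(/C(OCc2ccccc2)=C/c2ccc(OCc3ccccc3)cc2)c2c(OCc3ccccc3)cc(OCc3ccccc3)cc12 | intermediate
12 | 3,5-bis(benzyloxy)-6-{(Z)-2-(benzyloxy)-3-[4-(benzyloxy)phenyl]prop-2-enylidene}cyclohexa-2,4-dien-1-one, side chain syn to the carbonyl (not isolated) | O=C1C=C(OCc2ccccc2)C=C(OCc2ccccc2)/C1=C/C(OCc1ccccc1)=C/c1ccc(OCc2ccccc2)cc1 | intermediate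
13 | rac-3,5,7-tris(benzyloxy)-2-[4-(benzyloxy)phenyl]-2H-chromene | C(c1ccccc1)OC1=Cc2c(OCc3ccccc3)cc(OCc3ccccc3)cc2OC1c1ccc(OCc2ccccc2)cc1 | intermediate
14 | rac-5,7-bis(benzyloxy)-2-[4-(benzyloxy)phenyl]chroman-3-one | O=C1Cc2c(OCc3ccccc3)cc(OCc3ccccc3)cc2OC1c1ccc(OCc2ccccc2)cc1 | intermediate
15 | (2R,3R)-5,7-bis(benzyloxy)-2-[4-(benzyloxy)phenyl]chroman-3-ol (2,3-cis) | c1c(OCc3ccccc3)cc(OCc3ccccc3)c2c1O[C@H](c1ccc(OCc3ccccc3)cc1)[C@H](O)C2 | intermediate
16 | (2S,3S)-5,7-bis(benzyloxy)-2-[4-(benzyloxy)phenyl]chroman-3-ol (2,3-cis) | c1c(OCc3ccccc3)cc(OCc3ccccc3)c2c1O[C@@H](c1ccc(OCc3ccccc3)cc1)[C@@H](O)C2 | intermediate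
17 | (2S,3S)-5,7-bis(benzyloxy)-2-[4-(benzyloxy)phenyl]-3-hydroxychroman-4-ylium 2,3-dichloro-5,6-dicyano-4-hydroxyphenolate (ion pair, not isolated) | c1c(OCc3ccccc3)cc(OCc3ccccc3)c2c1O[C@@H](c1ccc(OCc3ccccc3)cc1)[C@@H](O)[CH+]2.[O-]c1c(Cl)c(Cl)c(O)c(C#N)c1C#N | intermediate
18 | (2S,3S,4R)-5,7-bis(benzyloxy)-2-[4-(benzyloxy)phenyl]-4-(2-hydroxyethoxy)chroman-3-ol (3,4-trans) | c1c(OCc3ccccc3)cc(OCc3ccccc3)c2c1O[C@@H](c1ccc(OCc3ccccc3)cc1)[C@@H](O)[C@@H]2OCCO | intermediate
19 | (2S,3S)-5,7-bis(benzyloxy)-2-[4-(benzyloxy)phenyl]-3-hydroxychroman-4-ylium trifluoromethanesulfonate (ion pair, not isolated) | c1c(OCc3ccccc3)cc(OCc3ccccc3)c2c1O[C@@H](c1ccc(OCc3ccccc3)cc1)[C@@H](O)[CH+]2.[O-]S(=O)(=O)C(F)(F)F | intermediate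
20 | hexa-O-benzyl ent-epiafzelechin-(4α→8)-epiafzelechin; upper unit (2S,3S,4S), lower unit (2R,3R) | c1c(OCc5ccccc5)cc(OCc5ccccc5)c2c1O[C@@H](c1ccc(OCc5ccccc5)cc1)[C@@H](O)[C@@H]2c1c(OCc5ccccc5)cc(OCc5ccccc5)c2c1O[C@H](c1ccc(OCc5ccccc5)cc1)[C@H](O)C2 | intermediate
21 | (2R,3R)-5,7-bis(benzyloxy)-2-[4-(benzyloxy)phenyl]-3-hydroxychroman-4-ylium 2,3-dichloro-5,6-dicyano-4-hydroxyphenolate (ion pair, not isolated) | c1c(OCc3ccccc3)cc(OCc3ccccc3)c2c1O[C@H](c1ccc(OCc3ccccc3)cc1)[C@H](O)[CH+]2.[O-]c1c(Cl)c(Cl)c(O)c(C#N)c1C#N | intermediate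
22 | (2R,3R,4S)-5,7-bis(benzyloxy)-2-[4-(benzyloxy)phenyl]-4-(2-hydroxyethoxy)chroman-3-ol (3,4-trans) | c1c(OCc3ccccc3)cc(OCc3ccccc3)c2c1O[C@H](c1ccc(OCc3ccccc3)cc1)[C@H](O)[C@H]2OCCO | intermediate
23 | (2R,3R)-5,7-bis(benzyloxy)-2-[4-(benzyloxy)phenyl]-3-hydroxychroman-4-ylium trifluoromethanesulfonate (ion pair, not isolated) | c1c(OCc3ccccc3)cc(OCc3ccccc3)c2c1O[C@H](c1ccc(OCc3ccccc3)cc1)[C@H](O)[CH+]2.[O-]S(=O)(=O)C(F)(F)F | intermediate
24 | nona-O-benzyl epiafzelechin-(4β→8)-ent-epiafzelechin-(4α→8)-epiafzelechin; upper (2R,3R,4R), middle (2S,3S,4R), lower (2R,3R) | c5ccccc5COc1ccc([C@H]2Oc3cc(OCc5ccccc5)cc(OCc5ccccc5)c3[C@H](c3c(OCc5ccccc5)cc(OCc5ccccc5)c4c3O[C@@H](c3ccc(OCc5ccccc5)cc3)[C@@H](O)[C@@H]4c3c(OCc5ccccc5)cc(OCc5ccccc5)c4c3O[C@H](c3ccc(OCc5ccccc5)cc3)[C@H](O)C4)[C@H]2O)cc1 | intermediate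
25 | epiafzelechin-(4β→8)-ent-epiafzelechin-(4α→8)-epiafzelechin (CNP0191553.2) | Oc1ccc([C@H]2Oc3cc(O)cc(O)c3[C@H](c3c(O)cc(O)c4c3O[C@@H](c3ccc(O)cc3)[C@@H](O)[C@@H]4c3c(O)cc(O)c4c3O[C@H](c3ccc(O)cc3)[C@H](O)C4)[C@H]2O)cc1 | target

**Step count.** Total: 12 steps. Longest linear sequence: 9 steps (5 → 6 → 9 → 13 → 14 → 16 → 18 → 20 → 24 → 25; steps 2, 3, 4, 5, 7, 8, 9, 11, 12).

**The three steps most likely to fail**

Step 4. The o-quinone methide may be intercepted by a second aryne before it cyclises, or the carbonyl group may add to the aryne in the reverse orientation, so that little of the 5,7-dioxygenated chromene forms. The fallback builds the same ketone without an aryne and sets out from 1 and 5. CH2=CHMgBr (THF, 0 °C) should add to 1 to give rac-1-[4-(benzyloxy)phenyl]prop-2-en-1-ol F1. Acid-catalysed Friedel–Crafts allylation of 5 with F1 (H2SO4 on SiO2, CH2Cl2) should give 3,5-bis(benzyloxy)-2-{(E)-3-[4-(benzyloxy)phenyl]prop-2-enyl}phenol F2 through the aryl-stabilised allyl cation. Dihydroxylation (OsO4 cat., NMO, acetone/H2O) should give the rac-(1S*,2S*) triol F3. Orthoformate cyclisation (HC(OEt)3, PPTS, 60 °C) should close the pyran ring with inversion at the benzylic carbon to the rac-2,3-trans 3-O-formate F4, and K2CO3/MeOH should free the rac-2,3-trans alcohol F5. Dess–Martin periodinane (CH2Cl2, rt) should oxidise F5 to ketone 14, where the route is rejoined.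

Step 6 (step 7 shares the risk). Epimerisation at C2 may be slower than reduction, so that the process becomes a simple kinetic resolution, or facial control at the hindered dialkyl-type ketone may be poor, leading to low enantiomeric purity or trans alcohol. The fallback sets out from 14 and replaces both step 6 and step 7. LiBH(s-Bu)3 (THF, −78 °C) should reduce 14 from the face opposite the 2-aryl group to the racemic cis alcohol, that is 15 and 16 together. Esterification with (S)-O-acetylmandelic acid (DCC, DMAP, CH2Cl2, 0 °C) should give the diastereomeric esters, the (2R,3R) ester F6 (from 15) and the (2S,3S) ester F7 (from 16), separable by chromatography or crystallisation. K2CO3/MeOH should then release 15 from F6 and 16 from F7, where the route is rejoined.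

Step 11. The electrophile may condense with itself through its own free C8, attack may occur at a C6 position, or the acid may cleave and scramble the first interflavan bond, giving oligomer mixtures. The fallback caps C8 of the upper unit with bromine; it sets out from 15 and uses dimer 20 unchanged. NBS (CH2Cl2, −78 °C) should brominate 15 at C8 to give the 8-bromo alcohol F8. DDQ/ethylene glycol/DMAP should convert F8 into the 8-bromo 4-(2-hydroxyethoxy) electrophile F9. Me3SiOTf (CH2Cl2, −78 °C) with a near-equimolar amount of 20 should give the 8-bromo nona-O-benzyl trimer F10, since F9 cannot alkylate itself. Hydrogenolysis (H2, Pd(OH)2/C, Et3N, THF/MeOH/H2O) should remove the benzyl groups and the bromine together and come back to the route at the target 25.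

**Further compounds**

F1 | step 4 | rac-1-[4-(benzyloxy)phenyl]prop-2-en-1-ol | C=CC(O)c1ccc(OCc2ccccc2)cc1
F2 | step 4 | 3,5-bis(benzyloxy)-2-{(E)-3-[4-(benzyloxy)phenyl]prop-2-enyl}phenol | Oc1cc(OCc2ccccc2)cc(OCc2ccccc2)c1C/C=C/c1ccc(OCc2ccccc2)cc1
F3 | step 4 | rac-(1S,2S)-3-[2,4-bis(benzyloxy)-6-hydroxyphenyl]-1-[4-(benzyloxy)phenyl]propane-1,2-diol (one enantiomer drawn) | O[C@@H](c1ccc(OCc2ccccc2)cc1)[C@@H](O)Cc1c(O)cc(OCc2ccccc2)cc1OCc1ccccc1
F4 | step 4 | rac-(2R,3S)-5,7-bis(benzyloxy)-2-[4-(benzyloxy)phenyl]chroman-3-yl formate (2,3-trans, one enantiomer drawn) | c1c(OCc3ccccc3)cc(OCc3ccccc3)c2c1O[C@H](c1ccc(OCc3ccccc3)cc1)[C@@H](OC=O)C2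
F5 | step 4 | rac-(2R,3S)-5,7-bis(benzyloxy)-2-[4-(benzyloxy)phenyl]chroman-3-ol (2,3-trans, one enantiomer drawn) | c1c(OCc3ccccc3)cc(OCc3ccccc3)c2c1O[C@H](c1ccc(OCc3ccccc3)cc1)[C@@H](O)C2
F6 | step 6 | (2R,3R)-5,7-bis(benzyloxy)-2-[4-(benzyloxy)phenyl]chroman-3-yl (S)-2-acetoxy-2-phenylacetate | c1c(OCc3ccccc3)cc(OCc3ccccc3)c2c1O[C@H](c1ccc(OCc3ccccc3)cc1)[C@H](OC(=O)[C@@H](OC(C)=O)c1ccccc1)C2
F7 | step 6 | (2S,3S)-5,7-bis(benzyloxy)-2-[4-(benzyloxy)phenyl]chroman-3-yl (S)-2-acetoxy-2-phenylacetate | c1c(OCc3ccccc3)cc(OCc3ccccc3)c2c1O[C@@H](c1ccc(OCc3ccccc3)cc1)[C@@H](OC(=O)[C@@H](OC(C)=O)c1ccccc1)C2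
F8 | step 11 | (2R,3R)-5,7-bis(benzyloxy)-2-[4-(benzyloxy)phenyl]-8-bromochroman-3-ol | Brc1c(OCc3ccccc3)cc(OCc3ccccc3)c2c1O[C@H](c1ccc(OCc3ccccc3)cc1)[C@H](O)C2
F9 | step 11 | (2R,3R,4S)-5,7-bis(benzyloxy)-2-[4-(benzyloxy)phenyl]-8-bromo-4-(2-hydroxyethoxy)chroman-3-ol | Brc1c(OCc3ccccc3)cc(OCc3ccccc3)c2c1O[C@H](c1ccc(OCc3ccccc3)cc1)[C@H](O)[C@H]2OCCO
F10 | step 11 | nona-O-benzyl trimer 24 with bromine at C8 of the upper unit | c5ccccc5COc1ccc([C@H]2Oc3c(Br)c(OCc5ccccc5)cc(OCc5ccccc5)c3[C@H](c3c(OCc5ccccc5)cc(OCc5ccccc5)c4c3O[C@@H](c3ccc(OCc5ccccc5)cc3)[C@@H](O)[C@@H]4c3c(OCc5ccccc5)cc(OCc5ccccc5)c4c3O[C@H](c3ccc(OCc5ccccc5)cc3)[C@H](O)C4)[C@H]2O)cc1
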